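**Retrosynthetic overview**
1. Target 20 ⇐ enone 18: the last step forms the C-8a–O bond by a hydroxyl-tethered conjugate hydration of the ring-fusion enone, which sets C-8a and C-3a.
2. 18 ⇐ 14 + 15: the butenolide is attached by hydroboration/B-alkyl Suzuki coupling of a C-5 vinyl group; the C-5 quaternary centre comes from Pd enolate vinylation anti to the C-6 methyl.
3. Seven-membered ring ⇐ 9: intramolecular B-alkyl Suzuki coupling onto a β-bromo enone; C-6 is set by Ir-catalysed branched crotylation.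
4. The five-membered ring is bought as 2,2-dimethylcyclopentane-1,3-dione; CBS reduction sets C-2 and Vilsmeier–Arnold bromoformylation fixes the enone regiochemistry.
5. Ring order: cyclopentane (from 1) → cycloheptenone (step 7) → butenolide (bought as 15, attached in step 9).

Assumption: the trans ring fusion of the target (3a-H anti to 8a-OH) is the more stable arrangement at the enolisable C-3a, so equilibration there converges on the target; azulene numbering is used (C-1 CMe2, C-2 CHOH, C-3a/C-8a ring fusion, C-4 C=O, C-5 quaternary, C-6 CHMe).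

**Step 1**
Reactants: 1 2,2-dimethylcyclopentane-1,3-dione
Product: 2 (R)-3-hydroxy-2,2-dimethylcyclopentan-1-one
Conditions: (S)-Me-CBS (10 mol%), BH3·SMe2 (0.7 equiv), THF, −20 °C; then H2O
Reagents that add atoms: none
Why: Corey–Bakshi–Shibata reduction desymmetrises the dione because the oxazaborolidine–borane complex treats the quaternary carbon as the large flank and the ring CH2 as the small one, so hydride sets the (R)-carbinol that becomes C-2, and the second carbonyl reacts more slowly.

**Step 2**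
Reactants: 2 (R)-3-hydroxy-2,2-dimethylcyclopentan-1-one
Product: 3 (R)-3-[(tert-butyldiphenylsilyl)oxy]-2,2-dimethylcyclopentan-1-one
Conditions: TBDPSCl, imidazole, DMAP (cat.), DMF, 40 °C
Reagents that add atoms: tert-butyl(chloro)diphenylsilane CC(C)(C)[Si](Cl)(c1ccccc1)c1ccccc1
Why: Standard silyl ether formation; TBDPS is chosen because it resists the Vilsmeier reagent, the Grignard reagent, the amide bases and the boranes that follow.

**Step 3**
Reactants: 3 (R)-3-[(tert-butyldiphenylsilyl)oxy]-2,2-dimethylcyclopentan-1-one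
Product: 4 (R)-2-bromo-4-[(tert-butyldiphenylsilyl)oxy]-3,3-dimethylcyclopent-1-ene-1-carbaldehyde
Conditions: PBr3, DMF, CHCl3, 0 °C → rt; then ice-water
Reagents that add atoms: N,N-dimethylformamide CN(C)C=O; phosphorus tribromide BrP(Br)Br; water O
Why: Vilsmeier–Haack–Arnold bromoformylation: the ketone can enolise only toward its single α-CH2, so the formyl carbon lands there and bromide replaces the activated oxygen on the former carbonyl carbon, which puts the leaving group at the future C-8a and the acyl carbon on the future C-3a with no regiochemical choice.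

**Step 4**
Reactants: 4 (R)-2-bromo-4-[(tert-butyldiphenylsilyl)oxy]-3,3-dimethylcyclopent-1-ene-1-carbaldehyde
Product: 5 1-[(4R)-2-bromo-4-[(tert-butyldiphenylsilyl)oxy]-3,3-dimethylcyclopent-1-en-1-yl]propan-1-ol (both carbinol epimers)
Conditions: EtMgBr, THF, −78 °C; then H2O
Reagents that add atoms: ethylmagnesium bromide CC[Mg]Br
Why: 1,2-Grignard addition to the aldehyde at low temperature; the vinyl bromide and silyl ether are inert, and the new carbinol centre is destroyed in the next step.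

**Step 5**
Reactants: 5 1-[(4R)-2-bromo-4-[(tert-butyldiphenylsilyl)oxy]-3,3-dimethylcyclopent-1-en-1-yl]propan-1-ol
Product: 6 1-[(4R)-2-bromo-4-[(tert-butyldiphenylsilyl)oxy]-3,3-dimethylcyclopent-1-en-1-yl]propan-1-one
Conditions: Dess–Martin periodinane, CH2Cl2, rt
Reagents that add atoms: none
Why: Dess–Martin oxidation of a secondary allylic alcohol to the enone under neutral conditions that leave the vinyl bromide and silyl ether untouched.

**Step 6**
Reactants: 6 1-[(4R)-2-bromo-4-[(tert-butyldiphenylsilyl)oxy]-3,3-dimethylcyclopent-1-en-1-yl]propan-1-one; 7 (E)-but-2-en-1-yl methyl carbonate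
Product: 9 (3R)-1-[(4R)-2-bromo-4-[(tert-butyldiphenylsilyl)oxy]-3,3-dimethylcyclopent-1-en-1-yl]-2,3-dimethylpent-4-en-1-one (C-2 epimers), via trimethylsilyl dienol ether 8 (not isolated)
Conditions: TMSOTf, Et3N, CH2Cl2, 0 °C, filter through pentane; then 7, [Ir(cod)Cl]2 (2 mol%), (Sa,Sc,Sc)-binaphthyl bis(1-phenylethyl)phosphoramidite (4 mol%), CsF (0.4 equiv), DME, 50 °C
Reagents that add atoms: none
Why: Soft enolisation gives the only possible silyl enol ether (ethyl side), and iridium-catalysed asymmetric allylic alkylation (Hartwig type, ligand enantiomer chosen for the (R) outcome) joins the enol carbon to the substituted terminus of the crotyl π-allyl, so the catalyst sets the methyl-bearing allylic centre (future C-6) while the epimeric α-centre is re-enolised in step 8.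

**Step 7**
Reactants: 9 (3R)-1-[(4R)-2-bromo-4-[(tert-butyldiphenylsilyl)oxy]-3,3-dimethylcyclopent-1-en-1-yl]-2,3-dimethylpent-4-en-1-one
Product: 11 (2R,6R)-2-[(tert-butyldiphenylsilyl)oxy]-1,1,5,6-tetramethyl-2,3,5,6,7,8-hexahydroazulen-4(1H)-one (C-5 epimers), via B-alkyl-9-BBN borane 10 (not isolated)
Conditions: 9-BBN (1.1 equiv), THF, 0 °C → rt; then Pd(dppf)Cl2 (10 mol%), AsPh3, K3PO4 (aq), DMF/THF (0.005 M), 50 °C
Reagents that add atoms: none
Why: Anti-Markovnikov hydroboration of the terminal alkene (faster than attack on the hindered cross-conjugated ketone) followed by intramolecular B-alkyl Suzuki–Miyaura coupling with the β-bromo enone closes the seven-membered ring at C-8/C-8a; no stereocentre is formed.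

**Step 8**
Reactants: 11 (2R,6R)-2-[(tert-butyldiphenylsilyl)oxy]-1,1,5,6-tetramethyl-2,3,5,6,7,8-hexahydroazulen-4(1H)-one; 12 bromoethene
Product: 14 (2R,5S,6R)-2-[(tert-butyldiphenylsilyl)oxy]-5-ethenyl-1,1,5,6-tetramethyl-2,3,5,6,7,8-hexahydroazulen-4(1H)-one, via lithium enolate 13 (not isolated)
Conditions: LiN(SiMe3)2, THF, −78 °C; then Pd2(dba)3 (2.5 mol%), P(tBu)3 (6 mol%), 12 (3 equiv), toluene, rt
Reagents that add atoms: none
Why: Kinetic deprotonation gives the cross-conjugated α'-enolate and palladium-catalysed enolate α-vinylation (Buchwald–Hartwig type) forms the quaternary centre, the vinyl group coupling on the enolate face opposite the pseudoaxial C-6 methyl so that the two methyls end up cis (5S).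

**Step 9**
Reactants: 14 (2R,5S,6R)-2-[(tert-butyldiphenylsilyl)oxy]-5-ethenyl-1,1,5,6-tetramethyl-2,3,5,6,7,8-hexahydroazulen-4(1H)-one; 15 4-bromofuran-2(5H)-one
Product: 17 (2R,5S,6R)-2-[(tert-butyldiphenylsilyl)oxy]-1,1,5,6-tetramethyl-5-[2-(5-oxo-2,5-dihydrofuran-3-yl)ethyl]-2,3,5,6,7,8-hexahydroazulen-4(1H)-one, via B-alkyl-9-BBN borane 16 (not isolated)
Conditions: 9-BBN (2 equiv), THF, rt → 50 °C; then 15, Pd(dppf)Cl2 (5 mol%), AsPh3, K3PO4 (aq), DMF, rt
Reagents that add atoms: none
Why: 9-BBN hydroborates only the monosubstituted vinyl group, and B-alkyl Suzuki–Miyaura coupling of the primary alkylborane with the vinylogous acyl bromide 15 delivers the complete ethyl-butenolide side chain without touching any stereocentre.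

**Step 10**
Reactants: 17 (2R,5S,6R)-2-[(tert-butyldiphenylsilyl)oxy]-1,1,5,6-tetramethyl-5-[2-(5-oxo-2,5-dihydrofuran-3-yl)ethyl]-2,3,5,6,7,8-hexahydroazulen-4(1H)-one
Product: 18 (2R,5S,6R)-2-hydroxy-1,1,5,6-tetramethyl-5-[2-(5-oxo-2,5-dihydrofuran-3-yl)ethyl]-2,3,5,6,7,8-hexahydroazulen-4(1H)-one
Conditions: HF·pyridine, THF, 0 °C → rt
Reagents that add atoms: none
Why: Fluoride desilylation under mildly acidic conditions that do not isomerise or open the base-sensitive butenolide.

**Step 11**
Reactants: 18 (2R,5S,6R)-2-hydroxy-1,1,5,6-tetramethyl-5-[2-(5-oxo-2,5-dihydrofuran-3-yl)ethyl]-2,3,5,6,7,8-hexahydroazulen-4(1H)-one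
Product: 20 (2R,3aS,5S,6R,8aS)-2,8a-dihydroxy-1,1,5,6-tetramethyl-5-[2-(5-oxo-2,5-dihydrofuran-3-yl)ethyl]octahydroazulen-4(1H)-one (target CNP0077405.1), via cyclic phenylboronate 19 (not isolated)
Conditions: PhB(OH)2 (1.5 equiv), quinuclidine (20 mol%), N,N'-bis[3,5-bis(trifluoromethyl)phenyl]thiourea (10 mol%), 4 Å MS, toluene, 40 °C; then pinacol, rt
Reagents that add atoms: phenylboronic acid OB(O)c1ccccc1
Why: Proposed new method: the C-2 hydroxyl condenses with PhB(OH)2 to a boronic hemiester whose amine-activated B–OH oxygen is held over one face of the thiourea-activated tetrasubstituted enone and adds 1,4 to C-8a, closing a dioxaborinane across the cis-1,3 positions of the cyclopentane, so the new C–O bond can only form syn to the C-2 oxygen (8aS); the enol is then protonated at C-3a opposite the boronate (or equilibrates under the amine) to the trans-fused 3aS ketone, and chelate formation supplies the driving force that plain hydration of a hindered enone lacks; the closest known reaction type is the amine/thiourea-catalysed boronic acid hemiester oxa-Michael addition (hydroxide-surrogate β-hydroxylation) of γ- and δ-hydroxy enones, which to my knowledge has not been shown for a fully substituted β-carbon at a ring fusion.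

**Compound list**
1 | 2,2-dimethylcyclopentane-1,3-dione | CC1(C)C(=O)CCC1=O | starting material
2 | (R)-3-hydroxy-2,2-dimethylcyclopentan-1-one | O=C1CC[C@@H](O)C1(C)C | intermediate
3 | (R)-3-[(tert-butyldiphenylsilyl)oxy]-2,2-dimethylcyclopentan-1-one | O=C1CC[C@@H](O[Si](c2ccccc2)(c2ccccc2)C(C)(C)C)C1(C)C | intermediate
4 | (R)-2-bromo-4-[(tert-butyldiphenylsilyl)oxy]-3,3-dimethylcyclopent-1-ene-1-carbaldehyde | BrC1=C(C=O)C[C@@H](O[Si](c2ccccc2)(c2ccccc2)C(C)(C)C)C1(C)C | intermediate
5 | 1-[(4R)-2-bromo-4-[(tert-butyldiphenylsilyl)oxy]-3,3-dimethylcyclopent-1-en-1-yl]propan-1-ol, carbinol epimers | BrC1=C(C(O)CC)C[C@@H](O[Si](c2ccccc2)(c2ccccc2)C(C)(C)C)C1(C)C | intermediate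
6 | 1-[(4R)-2-bromo-4-[(tert-butyldiphenylsilyl)oxy]-3,3-dimethylcyclopent-1-en-1-yl]propan-1-one | BrC1=C(C(=O)CC)C[C@@H](O[Si](c2ccccc2)(c2ccccc2)C(C)(C)C)C1(C)C | intermediate
7 | (E)-but-2-en-1-yl methyl carbonate | C/C=C/COC(=O)OC | starting material
8 | trimethylsilyl dienol ether of 6 (mainly Z, not isolated) | BrC1=C(/C(O[Si](C)(C)C)=C/C)C[C@@H](O[Si](c2ccccc2)(c2ccccc2)C(C)(C)C)C1(C)C | intermediate
9 | (3R)-1-[(4R)-2-bromo-4-[(tert-butyldiphenylsilyl)oxy]-3,3-dimethylcyclopent-1-en-1-yl]-2,3-dimethylpent-4-en-1-one, C-2 epimers | BrC1=C(C(=O)C(C)[C@H](C)C=C)C[C@@H](O[Si](c2ccccc2)(c2ccccc2)C(C)(C)C)C1(C)C | intermediate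
10 | B-alkyl-9-BBN borane from 9 (boron on the terminal carbon, not isolated) | BrC1=C(C(=O)C(C)[C@H](C)CCB2C3CCCC2CCC3)C[C@@H](O[Si](c2ccccc2)(c2ccccc2)C(C)(C)C)C1(C)C | intermediate
11 | (2R,6R)-2-[(tert-butyldiphenylsilyl)oxy]-1,1,5,6-tetramethyl-2,3,5,6,7,8-hexahydroazulen-4(1H)-one, C-5 epimers | C[C@@H]1CCC2=C(C[C@@H](O[Si](c3ccccc3)(c3ccccc3)C(C)(C)C)C2(C)C)C(=O)C1C | intermediate
12 | bromoethene (vinyl bromide) | C=CBr | starting material
13 | lithium enolate of 11 (C-4 O–Li, C-4=C-5, not isolated) | C[C@@H]1CCC2=C(C[C@@H](O[Si](c3ccccc3)(c3ccccc3)C(C)(C)C)C2(C)C)C(O[Li])=C1C | intermediate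
14 | (2R,5S,6R)-2-[(tert-butyldiphenylsilyl)oxy]-5-ethenyl-1,1,5,6-tetramethyl-2,3,5,6,7,8-hexahydroazulen-4(1H)-one | C[C@@H]1CCC2=C(C[C@@H](O[Si](c3ccccc3)(c3ccccc3)C(C)(C)C)C2(C)C)C(=O)[C@@]1(C)C=C | intermediate
15 | 4-bromofuran-2(5H)-one | O=C1C=C(Br)CO1 | starting material
16 | B-alkyl-9-BBN borane from 14 (boron on the terminal carbon, not isolated) | C[C@@H]1CCC2=C(C[C@@H](O[Si](c3ccccc3)(c3ccccc3)C(C)(C)C)C2(C)C)C(=O)[C@@]1(C)CCB1C2CCCC1CCC2 | intermediate
17 | (2R,5S,6R)-2-[(tert-butyldiphenylsilyl)oxy]-1,1,5,6-tetramethyl-5-[2-(5-oxo-2,5-dihydrofuran-3-yl)ethyl]-2,3,5,6,7,8-hexahydroazulen-4(1H)-one | C[C@@H]1CCC2=C(C[C@@H](O[Si](c3ccccc3)(c3ccccc3)C(C)(C)C)C2(C)C)C(=O)[C@@]1(C)CCC1=CC(=O)OC1 | intermediate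
18 | (2R,5S,6R)-2-hydroxy-1,1,5,6-tetramethyl-5-[2-(5-oxo-2,5-dihydrofuran-3-yl)ethyl]-2,3,5,6,7,8-hexahydroazulen-4(1H)-one | C[C@@H]1CCC2=C(C[C@@H](O)C2(C)C)C(=O)[C@@]1(C)CCC1=CC(=O)OC1 | intermediate
19 | cyclic phenylboronate of 20 (O-2 and O-8a bridged by B–Ph, not isolated) | C[C@@H]1CC[C@]2(OB(c3ccccc3)O4)[C@H](C[C@@H]4C2(C)C)C(=O)[C@@]1(C)CCC1=CC(=O)OC1 | intermediate
20 | (2R,3aS,5S,6R,8aS)-2,8a-dihydroxy-1,1,5,6-tetramethyl-5-[2-(5-oxo-2,5-dihydrofuran-3-yl)ethyl]octahydroazulen-4(1H)-one | C[C@@H]1CC[C@]2(O)[C@H](C[C@@H](O)C2(C)C)C(=O)[C@@]1(C)CCC1=CC(=O)OC1 | target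

**Total step count:** 11. **Longest linear sequence:** 11 (from 1).

**Three steps most likely to fail**

Step 7 (ring closure). The borane may reduce the ketone, and seven-membered closure by B-alkyl Suzuki coupling is slower than five- or six-membered closure. The fallback sets out from 9 and comes back at 11. Suzuki–Miyaura vinylation of the vinyl bromide with CH2=CHBF3K (Pd(dppf)Cl2, Cs2CO3, THF/H2O) gives the cross-conjugated triene ketone F1. Ring-closing metathesis of its two terminal vinyl groups with the second-generation Grubbs catalyst gives the cyclohepta-2,4-dienone F2. Hydrogenation of the disubstituted 7,8-alkene with H2 over RhCl(PPh3)3 spares the tetrasubstituted enone and gives 11.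

Step 8 (quaternary centre). The hindered tertiary enolate may couple slowly or with poor facial selectivity. The fallback sets out from 11 and comes back at 14. The enolate (LiN(iPr)2, THF, −78 °C) adds to acetaldehyde anti to the C-6 methyl and gives the β-hydroxy ketone F3. Syn-elimination with the Burgess reagent (toluene, 50 °C) can take a hydrogen only from the methyl group and gives 14.

Step 11 (proposed new step). The oxa-Michael addition to a fully substituted β-carbon next to a quaternary centre may be too slow or thermodynamically unfavourable. The fallback uses known chemistry, sets out from 18 and comes back at 20. Hydroxyl-directed epoxidation (VO(acac)2, tBuOOH, CH2Cl2) gives the α,β-epoxy ketone F4 with the oxirane syn to the C-2 hydroxyl. SmI2 (THF/MeOH, −90 °C) cleaves the C-3a–O bond and leaves the C-8a hydroxyl; brief exposure to Et3N equilibrates C-3a to the trans-fused 20.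

**Further compounds**
F1 | step 7 | (3R)-1-[(4R)-4-[(tert-butyldiphenylsilyl)oxy]-2-ethenyl-3,3-dimethylcyclopent-1-en-1-yl]-2,3-dimethylpent-4-en-1-one, C-2 epimers | C=CC1=C(C(=O)C(C)[C@H](C)C=C)C[C@@H](O[Si](c2ccccc2)(c2ccccc2)C(C)(C)C)C1(C)C
F2 | step 7 | 7,8-didehydro analogue of 11 (cyclohepta-2,4-dienone, C-5 epimers) | C[C@@H]1C=CC2=C(C[C@@H](O[Si](c3ccccc3)(c3ccccc3)C(C)(C)C)C2(C)C)C(=O)C1C
F3 | step 8 | 11 carrying a 1-hydroxyethyl group on C-5 anti to the 6-methyl (carbinol epimers) | C[C@@H]1CCC2=C(C[C@@H](O[Si](c3ccccc3)(c3ccccc3)C(C)(C)C)C2(C)C)C(=O)[C@@]1(C)C(C)O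
F4 | step 11 | 3a,8a-epoxide of 18, oxirane syn to the C-2 hydroxyl | C[C@@H]1CC[C@]2(O3)[C@@]3(C[C@@H](O)C2(C)C)C(=O)[C@@]1(C)CCC1=CC(=O)OC1
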